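The earlier runs and the new flask were generated by integration from invented constants.

A small charge of enzyme, 20 µM, works through 0.10 M of starting material in the amber flask. You want to know what stands there at 15 d.

in all of them: starting material 0.10 M
- amber: enzyme 20 µM; the very flask that is asked about, followed so far
- red: enzyme 10 µM; run made earlier
- flask: enzyme 20 µM; time 15 d

| run | time / d | starting material / % | target / % | side product / % |
|---|---|---|---|---|
| amber | 1.04 | 2.5 | 59.4 | 38.0 |
| amber | 2.08 | 0.6 | 58.1 | 40.5 |
| amber | 3.00 | 0.3 | 58.3 | 40.9 |
| amber | 4.00 | 0.1 | 58.2 | 42.0 |
| amber | 5.00 | 0.7 | 59.0 | 41.6 |
| amber | 6.00 | 0 | 58.8 | 41.4 |
| red | 1.04 | 6.4 | 48.7 | 44.3 |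
| red | 2.08 | 1.1 | 48.0 | 50.7 |
| red | 3.00 | 0.3 | 47.7 | 51.3 |
| red | 4.00 | 0 | 47.6 | 52.5 |
| red | 5.00 | 0.1 | 47.8 | 51.9 |
| red | 6.00 | 0.3 | 47.0 | 52.9 |

(standard deviation of a reading: 0.5 percentage points)

- percentages count the starting material that a species holds: one side product counts as two
- reactions considered so far: starting material + target -> side product; starting material + enzyme -> target + enzyme; 2 enzyme <-> resting dimer
- the reaction counts as stopped when no species that holds the starting material changes by six tenths of a point or more over the second half of the time

1. the state of affairs at 15 d: stopped, and by what, or still going (all of the starting material has reacted / no working catalyst is left / it is still moving)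
2. part of the starting material gone at 15 d
3. the target standing at 15 d, as a percentage of the starting material charged
4. the side product standing at 15 d, as a percentage of the starting material charged
5. amount of target if the flask were left three thousand times as long, in percent of the starting material charged

Enzyme turns starting material into target. Starting material plus target gives side product. Two enzyme can rest as a dimer. Each side product holds one unit that was once target. So don't stop at the target standing. Count the fraction left of the target made, the kept fraction:

kept fraction = target standing / (target standing + side product ÷ 2)

Take the amber readings from 3.00 d on. Their means are: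

target 58.6%, side product 41.5%

target made = 79.3%, kept fraction = 73.9%

Can you carry this number over from the red run? No. Red, with 10 µM of enzyme, keeps 64.6%, less than amber. So use amber's own value.

Is the amber plateau a stall with a dead enzyme? Look at the starting material. Amber's readings give a mean of 0.275% from 3.00 d on, below the scatter of 0.5 percentage points. Starting material is the limiting reagent.

Could that remainder still eat target? Suppose it all does. The loss step leaves target made unchanged, and the amber kept fraction slips to:

73.5%

So I commit to amber holding about 58.6% target and 41.5% side product at 15 d, and the same after the far longer wait.

The forecast states for 15 d: all of the starting material has reacted, with 100% gone, 58.5% target, 41.5% side product and 58.5% target after the long wait, since the “listed reactions all need starting material”.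

The flask gives for 15 d: all of the starting material has reacted, with 100% gone, 58.4% target, 41.6% side product and 58.4% target after the long wait.

    starting material + target → side product (k = 2.40 × 10⁻⁴ M⁻¹ s⁻¹)
    starting material + enzyme → target + enzyme, rate k2*[starting material]^1.5*[enzyme]/(1 + ([starting material]/Kh2)^1.5) (0.0780 M, k = 26.0 M⁻¹·⁵ s⁻¹)
    2 enzyme ⇌ resting dimer, settled at all times (K = 51000 M⁻¹)

Put through the same line, the flask's values give a kept fraction of 73.8%. Now charge a neighbour with 0.40 M of starting material, holding enzyme and time. It ends with 0% of its starting material left, 25.5% target and 74.5% side product. Its target made is 62.7%, and its kept fraction is 40.6%, lower than the flask's.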